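**Strategy.** The target is fisetinidol-(4α→6)-catechin. The route rests on disconnecting the aryl ether bond O1–C8a of ring C of the upper unit: O1 is carried as the carbonyl oxygen of an aryl ketone at C2 and C8a of ring A as a bromide. A copper-catalysed enolate O-arylation of a β,β-diaryl ketone, whose C4 already bears ring A and C6 of a protected 8-bromocatechin, closes ring C as a 4-aryl-4H-chromene. The C2=C3 enol ether so formed is hydroborated anti to the C4 aryl group, which installs C2–H and C3–OH in the all-trans arrangement. C4 itself comes from a rhodium-catalysed asymmetric conjugate arylation.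

Key step: step 9

Remark on numbering: flavan numbering (O1, C2–C4, C4a, C5–C8, C8a, primes for ring B) is used for both units and for their open-chain precursors. "Upper unit" is the 5-deoxy (fisetinidol) unit and "lower unit" the catechin unit.

Assumption: the diene ligand antipode named in step 8 is the one expected to deliver the aryl group to the Re face of C-β of enone 9. If the sense found is the opposite, the antipodal ligand is used and nothing else changes.

**Step 1**
Reactants: 1 (+)-catechin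
Product: 2 5,7,3',4'-tetra-O-benzyl-(+)-catechin
Conditions: BnBr (4.4 equiv), K2CO3, DMF, 0 °C to rt
Reagents that add atoms: benzyl bromide, BrCc1ccccc1
Why: Williamson etherification in which K2CO3 deprotonates only the four phenols, so the aliphatic 3-OH stays free and the C2 and C3 stereocentres are untouched.

**Step 2**
Reactants: 2 5,7,3',4'-tetra-O-benzyl-(+)-catechin
Product: 3 3,5,7,3',4'-penta-O-benzyl-(+)-catechin
Conditions: NaH, BnBr, DMF, 0 °C to rt
Reagents that add atoms: benzyl bromide, BrCc1ccccc1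
Why: Williamson etherification of the secondary alkoxide; with all phenols already capped the flavan cannot epimerise at C2 through a quinone methide.

**Step 3**
Reactants: 3 3,5,7,3',4'-penta-O-benzyl-(+)-catechin
Product: 4 8-bromo-3,5,7,3',4'-penta-O-benzylcatechin
Conditions: NBS, CH2Cl2, −20 °C to rt
Reagents that add atoms: N-bromosuccinimide, O=C1CCC(=O)N1Br
Why: electrophilic aromatic bromination of the phloroglucinol-type ring A, which is far more electron-rich than ring B and reacts at C8, the more accessible of its two free positions, so that C6 remains as the only open nucleophilic site.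

**Step 4**
Reactants: 4 8-bromo-3,5,7,3',4'-penta-O-benzylcatechin
Product: 6 8-bromo-3,5,7,3',4'-penta-O-benzylcatechin-6-carbaldehyde, via C6 iminium chloride 5 (not isolated)
Conditions: POCl3, DMF, 0 to 70 °C; then aq. NaOAc
Reagents that add atoms: N,N-dimethylformamide, CN(C)C=O; water, O
Why: Vilsmeier–Haack formylation in which the chloroiminium ion attacks C6, the only unsubstituted position of the activated ring A, and the iminium salt is hydrolysed on work-up.

**Step 5**
Reactants: 6 8-bromo-3,5,7,3',4'-penta-O-benzylcatechin-6-carbaldehyde; 7 1-[3,4-bis(benzyloxy)phenyl]ethanone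
Product: 9 (E)-1-[3,4-bis(benzyloxy)phenyl]-3-(8-bromo-3,5,7,3',4'-penta-O-benzylcatechin-6-yl)prop-2-en-1-one, via aldol adduct 8 (not isolated)
Conditions: KOH, EtOH/THF, rt to 40 °C
Reagents that add atoms: none
Why: Claisen–Schmidt condensation in which the aldol adduct dehydrates by E1cB to the conjugated (E)-enone, the thermodynamically favoured isomer.

**Step 6**
Reactants: 10 1-(benzyloxy)-3-bromobenzene
Product: 11 4-(benzyloxy)-2-bromo-1-iodobenzene
Conditions: NIS, TFA (cat.), MeCN, rt
Reagents that add atoms: N-iodosuccinimide, O=C1CCC(=O)N1I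
Why: electrophilic aromatic iodination that should occur para to the benzyloxy group, the strongest director on the ring.

**Step 7**
Reactants: 11 4-(benzyloxy)-2-bromo-1-iodobenzene
Product: 14 [4-(benzyloxy)-2-bromophenyl]boronic acid, via arylmagnesium chloride 12 (not isolated), via dimethyl arylboronate 13 (not isolated)
Conditions: iPrMgCl·LiCl, THF, −20 °C; B(OMe)3, −20 °C to rt; aq. HCl
Reagents that add atoms: trimethyl borate, COB(OC)OC; water, O
Why: iodine–magnesium exchange is selective for C–I over C–Br at −20 °C, where the ortho-bromoaryl Grignard reagent does not eliminate to an aryne, and borate trapping followed by hydrolysis gives the boronic acid.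

**Step 8**
Reactants: 9 (E)-enone; 14 [4-(benzyloxy)-2-bromophenyl]boronic acid
Product: 15 (3R)-3-[4-(benzyloxy)-2-bromophenyl]-1-[3,4-bis(benzyloxy)phenyl]-3-(8-bromo-3,5,7,3',4'-penta-O-benzylcatechin-6-yl)propan-1-one
Conditions: [RhCl(C2H4)2]2 (2.5 mol %), (1R,4R)-2,5-diphenylbicyclo[2.2.2]octa-2,5-diene (5.5 mol %), 14 (3 equiv), aq. KOH (0.5 equiv), dioxane/H2O, 50 °C
Reagents that add atoms: none
Why: Hayashi–Miyaura rhodium-catalysed asymmetric 1,4-addition of an arylboronic acid to an (E)-enone, in which the chiral diene ligand should direct the aryl group to the Re face of C-β and so set the (R)-configured diarylmethine carbon (the future C4) under catalyst control, independent of the remote catechin stereocentres.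

**Step 9**
Reactants: 15 β,β-diaryl ketone
Product: 16 (4S)-7-(benzyloxy)-2-[3,4-bis(benzyloxy)phenyl]-4-(8-bromo-3,5,7,3',4'-penta-O-benzylcatechin-6-yl)-4H-chromene
Conditions: CuI (10 mol %), 1,10-phenanthroline (20 mol %), K3PO4 (2 equiv), DMF, 100 °C, argon
Reagents that add atoms: none
Why: K3PO4 forms the (Z)-enolate of the aryl ketone reversibly, the copper enolate adds oxidatively into the neighbouring C8a–Br bond, and C–O reductive elimination gives the cyclic enol ether (Ullmann-type coupling). The closest known reaction type is the copper- or palladium-catalysed intramolecular O-arylation of ketone enolates that gives benzofurans and 4H-chromenes. Ring C closes as a six-membered ring by 6-exo attack of the enolate oxygen O1 on the ipso carbon C8a with loss of bromide, whereas C-arylation would need a four-membered ring and is excluded. No stereocentre is formed: C4 is not alpha to the carbonyl group and keeps its configuration, and the ring fixes the geometry of the new C2=C3 bond. The selectivity needed is between the two aryl bromides, and it is secured because only C8a–Br has a tethered nucleophile, while C8–Br of the lower unit is flanked by two oxygen substituents and has no partner within reach.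

**Step 10**
Reactants: 16 4-aryl-4H-chromene
Product: 18 8-bromo-octa-O-benzyl-fisetinidol-(4α→6)-catechin, (2R,3S,4S) in the upper unit with free 3-OH, via C3 alkylborane 17 (not isolated)
Conditions: BH3·THF, THF, 0 °C to rt; then aq. NaOH, H2O2, 0 °C
Reagents that add atoms: hydrogen peroxide, OO
Why: hydroboration–oxidation of a cyclic enol ether in which boron adds to C3 (β to O1 and to ring B) and hydrogen to C2, syn and from the face opposite the pseudoaxial C4 aryl group, so that the three ring substituents end up all-trans, and oxidation proceeds with retention at C3.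

**Step 11**
Reactants: 18 8-bromo-octa-O-benzyl dimer
Product: 19 fisetinidol-(4α→6)-catechin (CNP0141631.1)
Conditions: H2 (1 atm), Pd(OH)2/C, Et3N, THF/MeOH/H2O, rt
Reagents that add atoms: none
Why: hydrogenolysis of the eight benzyl ethers and hydrodebromination of C8–Br over Pearlman's catalyst, with Et3N capturing HBr so that the acid-labile interflavan bond and the stereocentres are not touched.

**Compound list**

1 | (+)-catechin, (2R,3S)-2-(3,4-dihydroxyphenyl)chromane-3,5,7-triol | Oc1cc(O)cc2c1C[C@H](O)[C@@H](c1ccc(O)c(O)c1)O2 | starting material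
2 | 5,7,3',4'-tetra-O-benzyl-(+)-catechin | c1ccccc1COc1cc(OCc3ccccc3)cc2c1C[C@H](O)[C@@H](c1ccc(OCc3ccccc3)c(OCc3ccccc3)c1)O2 | intermediate
3 | 3,5,7,3',4'-penta-O-benzyl-(+)-catechin | c1ccccc1COc1cc(OCc3ccccc3)cc2c1C[C@H](OCc1ccccc1)[C@@H](c1ccc(OCc3ccccc3)c(OCc3ccccc3)c1)O2 | intermediate
4 | 8-bromo-3,5,7,3',4'-penta-O-benzylcatechin | c1ccccc1COc1cc(OCc3ccccc3)c(Br)c2c1C[C@H](OCc1ccccc1)[C@@H](c1ccc(OCc3ccccc3)c(OCc3ccccc3)c1)O2 | intermediate
5 | C6 (dimethyliminio)methyl derivative of 4, chloride salt | c1ccccc1COc1c(C=[N+](C)C)c(OCc3ccccc3)c(Br)c2c1C[C@H](OCc1ccccc1)[C@@H](c1ccc(OCc3ccccc3)c(OCc3ccccc3)c1)O2.[Cl-] | intermediate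
6 | 8-bromo-3,5,7,3',4'-penta-O-benzylcatechin-6-carbaldehyde | c1ccccc1COc1c(C=O)c(OCc3ccccc3)c(Br)c2c1C[C@H](OCc1ccccc1)[C@@H](c1ccc(OCc3ccccc3)c(OCc3ccccc3)c1)O2 | intermediate
7 | 1-[3,4-bis(benzyloxy)phenyl]ethanone | CC(=O)c1ccc(OCc2ccccc2)c(OCc2ccccc2)c1 | starting material
8 | aldol adduct, 3-hydroxy-1-[3,4-bis(benzyloxy)phenyl]-3-(8-bromo-penta-O-benzylcatechin-6-yl)propan-1-one (carbinol epimers) | c1ccccc1COc1c(C(O)CC(=O)c3ccc(OCc4ccccc4)c(OCc4ccccc4)c3)c(OCc3ccccc3)c(Br)c2c1C[C@H](OCc1ccccc1)[C@@H](c1ccc(OCc3ccccc3)c(OCc3ccccc3)c1)O2 | intermediate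
9 | (E)-1-[3,4-bis(benzyloxy)phenyl]-3-(8-bromo-3,5,7,3',4'-penta-O-benzylcatechin-6-yl)prop-2-en-1-one | c1ccccc1COc1c(/C=C/C(=O)c3ccc(OCc4ccccc4)c(OCc4ccccc4)c3)c(OCc3ccccc3)c(Br)c2c1C[C@H](OCc1ccccc1)[C@@H](c1ccc(OCc3ccccc3)c(OCc3ccccc3)c1)O2 | intermediate
10 | 1-(benzyloxy)-3-bromobenzene | Brc1cccc(OCc2ccccc2)c1 | starting material
11 | 4-(benzyloxy)-2-bromo-1-iodobenzene | Ic1ccc(OCc2ccccc2)cc1Br | intermediate
12 | [4-(benzyloxy)-2-bromophenyl]magnesium chloride | Cl[Mg]c1ccc(OCc2ccccc2)cc1Br | intermediate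
13 | dimethyl [4-(benzyloxy)-2-bromophenyl]boronate | COB(OC)c1ccc(OCc2ccccc2)cc1Br | intermediate
14 | [4-(benzyloxy)-2-bromophenyl]boronic acid | OB(O)c1ccc(OCc2ccccc2)cc1Br | intermediate
15 | (3R)-3-[4-(benzyloxy)-2-bromophenyl]-1-[3,4-bis(benzyloxy)phenyl]-3-(8-bromo-3,5,7,3',4'-penta-O-benzylcatechin-6-yl)propan-1-one | O=C(c1ccc(OCc2ccccc2)c(OCc2ccccc2)c1)C[C@@H](c1ccc(OCc2ccccc2)cc1Br)c1c(OCc3ccccc3)c(Br)c2c(c1OCc1ccccc1)C[C@H](OCc1ccccc1)[C@@H](c1ccc(OCc3ccccc3)c(OCc3ccccc3)c1)O2 | intermediate
16 | (4S)-7-(benzyloxy)-2-[3,4-bis(benzyloxy)phenyl]-4-(8-bromo-3,5,7,3',4'-penta-O-benzylcatechin-6-yl)-4H-chromene | c1ccccc1COc1ccc2c(c1)OC(c1ccc(OCc3ccccc3)c(OCc3ccccc3)c1)=C[C@@H]2c1c(OCc3ccccc3)c(Br)c2c(c1OCc1ccccc1)C[C@H](OCc1ccccc1)[C@@H](c1ccc(OCc3ccccc3)c(OCc3ccccc3)c1)O2 | intermediate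
17 | C3 alkylborane of 16 (BH2 at C3, cis to H at C2, anti to the C4 aryl group) | c1ccccc1COc1ccc2c(c1)O[C@H](c1ccc(OCc3ccccc3)c(OCc3ccccc3)c1)[C@@H](B)[C@@H]2c1c(OCc3ccccc3)c(Br)c2c(c1OCc1ccccc1)C[C@H](OCc1ccccc1)[C@@H](c1ccc(OCc3ccccc3)c(OCc3ccccc3)c1)O2 | intermediate
18 | 8-bromo-octa-O-benzyl-fisetinidol-(4α→6)-catechin, upper unit (2R,3S,4S) with free 3-OH, lower unit (2R,3S) | c1ccccc1COc1ccc2c(c1)O[C@H](c1ccc(OCc3ccccc3)c(OCc3ccccc3)c1)[C@@H](O)[C@@H]2c1c(OCc3ccccc3)c(Br)c2c(c1OCc1ccccc1)C[C@H](OCc1ccccc1)[C@@H](c1ccc(OCc3ccccc3)c(OCc3ccccc3)c1)O2 | intermediate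
19 | fisetinidol-(4α→6)-catechin, upper unit (2R,3S,4S), lower unit (2R,3S) | Oc1ccc2c(c1)O[C@H](c1ccc(O)c(O)c1)[C@@H](O)[C@@H]2c1c(O)cc2c(c1O)C[C@H](O)[C@@H](c1ccc(O)c(O)c1)O2 | target

**Step count and risks**

Total step count: 11. Longest linear sequence: 9 steps (steps 1–5 and 8–11).

Steps most likely to fail:

1. Step 8. Insertion of the hindered, electron-rich enone into the aryl–rhodium bond may be slow, so that protodeboronation of the ortho-bromo boronic acid outruns addition, or the facial selectivity may erode. The fallback sets out from aldehyde 6 and comes back at ketone 15. Horner–Wadsworth–Emmons olefination of 6 with diethyl {2-oxo-2-[(4R)-2-oxo-4-phenyl-1,3-oxazolidin-3-yl]ethyl}phosphonate (LiCl, iPr2NEt, MeCN) should give the (E)-N-enoyl oxazolidinone F1. Conjugate addition of arylmagnesium chloride 12 mediated by CuBr·SMe2 (THF, −40 °C) to the chelated imide, anti to the phenyl group of the auxiliary, should give the (R)-configured adduct F2. Transamidation with MeNH(OMe)·HCl and AlMe3 gives the Weinreb amide F3, and addition of [3,4-bis(benzyloxy)phenyl]magnesium bromide F4 (from 4-bromo-1,2-bis(benzyloxy)benzene and Mg) gives 15.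

2. Step 9. The enolate O-arylation may stall through steric shielding of C8a by the neighbouring diarylmethine, with hydrodebromination or oxidation of the chromene taking over. The fallback sets out from ketone 15 and comes back at chromene 16. It replaces cross-coupling by an elimination–addition ring closure: lithium 2,2,6,6-tetramethylpiperidide (2.5 equiv, THF, −78 to 0 °C) forms the enolate and then lithiates C8–H between bromine and the benzyloxy group of ring A. Loss of LiBr gives the C8–C8a aryne, the enolate oxygen adds to C8a (the position favoured both by the tether and by the adjacent alkoxy group), and the C8 anion is protonated on work-up.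

3. Step 10. Facial or regiochemical control of the hydroboration may be lost, or the β-aryloxy borane may eliminate with opening of ring C. The fallback sets out from chromene 16 and comes back at 18. Dihydroxylation with OsO4 (cat.) and N-methylmorpholine N-oxide (acetone/H2O) anti to the C4 aryl group should give the (2R,3S,4S)-2,3-cis-diol hemiketal F5. Ionic reduction with Et3SiH and BF3·OEt2 (CH2Cl2, −40 °C) then removes the anomeric hydroxyl through the C2 oxocarbenium ion; axial hydride delivery on the face opposite the C4 aryl group should give the all-equatorial, all-trans product 18.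

**Further compounds**

F1 | step 8 | (4R)-3-[(E)-3-(8-bromo-3,5,7,3',4'-penta-O-benzylcatechin-6-yl)prop-2-enoyl]-4-phenyl-1,3-oxazolidin-2-one | O=C1OC[C@@H](c2ccccc2)N1C(=O)/C=C/c1c(OCc3ccccc3)c(Br)c2c(c1OCc1ccccc1)C[C@H](OCc1ccccc1)[C@@H](c1ccc(OCc3ccccc3)c(OCc3ccccc3)c1)O2
F2 | step 8 | (4R)-3-[(3R)-3-[4-(benzyloxy)-2-bromophenyl]-3-(8-bromo-3,5,7,3',4'-penta-O-benzylcatechin-6-yl)propanoyl]-4-phenyl-1,3-oxazolidin-2-one | O=C1OC[C@@H](c2ccccc2)N1C(=O)C[C@@H](c1ccc(OCc2ccccc2)cc1Br)c1c(OCc3ccccc3)c(Br)c2c(c1OCc1ccccc1)C[C@H](OCc1ccccc1)[C@@H](c1ccc(OCc3ccccc3)c(OCc3ccccc3)c1)O2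
F3 | step 8 | (3R)-3-[4-(benzyloxy)-2-bromophenyl]-3-(8-bromo-3,5,7,3',4'-penta-O-benzylcatechin-6-yl)-N-methoxy-N-methylpropanamide | CON(C)C(=O)C[C@@H](c1ccc(OCc2ccccc2)cc1Br)c1c(OCc3ccccc3)c(Br)c2c(c1OCc1ccccc1)C[C@H](OCc1ccccc1)[C@@H](c1ccc(OCc3ccccc3)c(OCc3ccccc3)c1)O2
F4 | step 8 | [3,4-bis(benzyloxy)phenyl]magnesium bromide | Br[Mg]c1ccc(OCc2ccccc2)c(OCc2ccccc2)c1
F0 | step 9 | none | none
F5 | step 10 | (2R,3S,4S)-2,3-cis-diol hemiketal of 16 (2-OH and 3-OH both anti to the C4 aryl group) | c1ccccc1COc1ccc2c(c1)O[C@](O)(c1ccc(OCc3ccccc3)c(OCc3ccccc3)c1)[C@@H](O)[C@@H]2c1c(OCc3ccccc3)c(Br)c2c(c1OCc1ccccc1)C[C@H](OCc1ccccc1)[C@@H](c1ccc(OCc3ccccc3)c(OCc3ccccc3)c1)O2
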